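Ring C is disconnected at O1–C8a. With that bond cut, ring A (C5‑O, C7‑O, C8‑OMe) and ring B (C2'‑O, C4'‑O, C5'‑OMe) are the same aryl group. C2, C3 and C4 with both rings therefore collapse to one symmetric 2‑methoxy‑1,3‑diaryl‑1,3‑dione carrying a bromine beside each carbonyl‑bearing carbon. A copper‑catalysed intramolecular O‑arylation of its enolate forms the pyranone and fixes O1 next to the C8 methoxy group in one operation. The unused bromine and the four benzyl ethers are removed together in a final hydrogenolysis. Both halves of the diketone come from a single aldehyde made from 5‑bromoresorcinol.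

Key step: step 10

Remark on the chemistry: the target is achiral. The carbinol centres created in steps 6 and 8 are formed without control and are erased in steps 7 and 9, so no configuration has to be set.

Step 1
Reactants: 1 5‑bromoresorcinol; 2 benzyl bromide (two equivalents are consumed)
Product: 3 1,3‑bis(benzyloxy)‑5‑bromobenzene
Conditions: BnBr (2.2 equiv), K2CO3, DMF, 60 °C
Reagents that add atoms: benzyl bromide (second equivalent), BrCc1ccccc1
Why: Double Williamson ether synthesis; each of the two phenoxides of 1 is alkylated by one molecule of the benzylic bromide, and 1 offers no competing site.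

Step 2
Reactants: 3 1,3‑bis(benzyloxy)‑5‑bromobenzene
Product: 5 2,4‑bis(benzyloxy)‑6‑bromobenzaldehyde, via aryl iminium chloride 4 (not isolated)
Conditions: POCl3, DMF, 0 → 80 °C; then aq NaOAc
Reagents that add atoms: N,N‑dimethylformamide, CN(C)C=O; water, O
Why: Vilsmeier–Haack formylation; the chloroiminium ion should attack the carbon para to one benzyloxy group and ortho to the other, which is the position beside bromine, in preference to the more crowded carbon between the two ethers, and benzyl ethers tolerate the conditions.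

Step 3
Reactants: 5 2,4‑bis(benzyloxy)‑6‑bromobenzaldehyde
Product: 7 2,4‑bis(benzyloxy)‑6‑bromophenol, via aryl formate 6 (not isolated)
Conditions: mCPBA, CH2Cl2, 0 °C → rt; then K2CO3, MeOH, rt
Reagents that add atoms: mCPBA (3‑chloroperoxybenzoic acid), OOC(=O)c1cccc(Cl)c1
Why: Baeyer–Villiger oxidation of an electron‑rich aryl aldehyde (the peracid form of the Dakin reaction); the dialkoxyaryl group migrates to give the formate, and mild methanolysis frees the phenol without touching the benzyl ethers or the bromide.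

Step 4
Reactants: 7 2,4‑bis(benzyloxy)‑6‑bromophenol
Product: 8 1,5‑bis(benzyloxy)‑3‑bromo‑2‑methoxybenzene
Conditions: MeI, K2CO3, DMF, rt
Reagents that add atoms: iodomethane, CI
Why: Williamson O‑methylation; the phenoxide flanked by bromine and a benzyloxy group should still react readily with the small electrophile.

Step 5
Reactants: 8 1,5‑bis(benzyloxy)‑3‑bromo‑2‑methoxybenzene
Product: 10 4,6‑bis(benzyloxy)‑2‑bromo‑3‑methoxybenzaldehyde, via aryl iminium chloride 9 (not isolated)
Conditions: POCl3, DMF, 0 → 90 °C; then aq NaOAc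
Reagents that add atoms: N,N‑dimethylformamide, CN(C)C=O; water, O
Why: Vilsmeier–Haack formylation with the same selectivity as step 2; C4 of 8, beside bromine, is the only free carbon para to a benzyloxy group, whereas C6 lies between two benzyloxy groups, one of which is pushed toward it by the neighbouring methoxy group.

Step 6
Reactants: 10 4,6‑bis(benzyloxy)‑2‑bromo‑3‑methoxybenzaldehyde; 11 tributyl(methoxymethyl)stannane
Product: 13 rac‑1‑[4,6‑bis(benzyloxy)‑2‑bromo‑3‑methoxyphenyl]‑2‑methoxyethan‑1‑ol, via methoxymethyllithium 12 (not isolated)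
Conditions: Bu3SnCH2OMe (1.2 equiv), n‑BuLi (1.1 equiv), THF, −78 °C; transferred onto 10 in THF, −78 °C; aq NH4Cl
Reagents that add atoms: none
Why: Tin–lithium exchange gives the α‑alkoxy organolithium, which should add 1,2 to the aldehyde much faster than it exchanges with the aryl bromide at −78 °C (no butyllithium is left over); the carbinol centre is racemic and is erased in step 7.

Step 7
Reactants: 13 rac‑1‑[4,6‑bis(benzyloxy)‑2‑bromo‑3‑methoxyphenyl]‑2‑methoxyethan‑1‑ol
Product: 14 1‑[4,6‑bis(benzyloxy)‑2‑bromo‑3‑methoxyphenyl]‑2‑methoxyethan‑1‑one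
Conditions: Dess–Martin periodinane, CH2Cl2, rt
Reagents that add atoms: none
Why: Dess–Martin oxidation of a secondary benzylic alcohol to the aryl ketone under neutral conditions that leave the benzyl ethers, the aryl bromide and the α‑methoxy group alone.

Step 8
Reactants: 14 1‑[4,6‑bis(benzyloxy)‑2‑bromo‑3‑methoxyphenyl]‑2‑methoxyethan‑1‑one; 10 4,6‑bis(benzyloxy)‑2‑bromo‑3‑methoxybenzaldehyde
Product: 16 1,3‑bis[4,6‑bis(benzyloxy)‑2‑bromo‑3‑methoxyphenyl]‑3‑hydroxy‑2‑methoxypropan‑1‑one (racemic diastereomer mixture), via lithium enolate 15 (not isolated)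
Conditions: LiN(SiMe3)2 (1.1 equiv), THF, −78 °C; then 10, −78 °C; AcOH, −78 °C
Reagents that add atoms: none
Why: Directed crossed aldol addition; the preformed chelated lithium enolate of the α‑methoxy ketone adds to the non‑enolisable aldehyde and the aldolate is protonated cold to suppress retro‑aldol, while the two new stereocentres are left uncontrolled because step 9 removes both.

Step 9
Reactants: 16 1,3‑bis[4,6‑bis(benzyloxy)‑2‑bromo‑3‑methoxyphenyl]‑3‑hydroxy‑2‑methoxypropan‑1‑one
Product: 17 1,3‑bis[4,6‑bis(benzyloxy)‑2‑bromo‑3‑methoxyphenyl]‑2‑methoxypropane‑1,3‑dione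
Conditions: Dess–Martin periodinane, CH2Cl2, 0 °C → rt
Reagents that add atoms: none
Why: Dess–Martin oxidation of a β‑hydroxy ketone to the 1,3‑diketone, avoiding the basic or strongly acidic media in which the aldol could revert or dehydrate; the product is symmetric about C2, so both stereocentres vanish.

Step 10
Reactants: 17 1,3‑bis[4,6‑bis(benzyloxy)‑2‑bromo‑3‑methoxyphenyl]‑2‑methoxypropane‑1,3‑dione
Product: 19 5,7‑bis(benzyloxy)‑2‑[4,6‑bis(benzyloxy)‑2‑bromo‑3‑methoxyphenyl]‑3,8‑dimethoxychromen‑4‑one, via caesium enolate 18 (not isolated)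
Conditions: CuI (10 mol %), 1,10‑phenanthroline (20 mol %), Cs2CO3 (2 equiv), toluene, 100 °C, Ar
Reagents that add atoms: none
Why: Copper‑catalysed intramolecular Ullmann‑type O‑arylation: carbonate deprotonates C2, the enolate binds monovalent copper through oxygen, the metal inserts into the C–Br bond ortho to the other carbonyl‑bearing carbon to give a trivalent aryl copper chelate, and C–O reductive elimination releases the pyranone. The closest known reaction type is the copper‑catalysed cyclisation of 1‑(2‑bromoaryl)‑1,3‑diones to chromones and flavones. Ring C closes as a six‑membered ring by bonding of the enolate oxygen to the aromatic sp2 carbon that bore bromine, with the departing bromide outside the new ring and the enol double bond inside it; no stereocentre is created. O‑ versus C‑arylation is decided by ring size, because C2 or the oxygen of the nearer carbonyl could only form a strained four‑membered ring, and the choice between the two aroyl arms is immaterial since they are identical. The position of the bromine dictates where O1 is attached, so the oxygen ends next to the C8 methoxy group and the 6‑methoxy isomer cannot form. Once the enolate is consumed the second bromide has no partner and is carried on as the C6' bromine of 19.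

Step 11
Reactants: 19 5,7‑bis(benzyloxy)‑2‑[4,6‑bis(benzyloxy)‑2‑bromo‑3‑methoxyphenyl]‑3,8‑dimethoxychromen‑4‑one
Product: 20 5,7,2',4'‑tetrahydroxy‑3,8,5'‑trimethoxyflavone
Conditions: H2 (1 atm), 10% Pd/C, NaOAc, THF–MeOH, rt
Reagents that add atoms: none
Why: Catalytic hydrogenolysis should cleave the four benzyl aryl ethers and, with acetate trapping HBr, hydrodehalogenate the C6' bromide in the same flask, while the fully substituted C2=C3 bond of the 3‑methoxyflavone is not reduced under these mild conditions.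

Compound list
1 | 5‑bromoresorcinol (5‑bromobenzene‑1,3‑diol) | Oc1cc(O)cc(Br)c1 | starting material
2 | benzyl bromide | BrCc1ccccc1 | starting material
3 | 1,3‑bis(benzyloxy)‑5‑bromobenzene | Brc1cc(OCc2ccccc2)cc(OCc2ccccc2)c1 | intermediate
4 | N‑[2,4‑bis(benzyloxy)‑6‑bromobenzylidene]‑N‑methylmethanaminium chloride (not isolated) | C[N+](C)=Cc1c(Br)cc(OCc2ccccc2)cc1OCc1ccccc1.[Cl-] | intermediate
5 | 2,4‑bis(benzyloxy)‑6‑bromobenzaldehyde | O=Cc1c(Br)cc(OCc2ccccc2)cc1OCc1ccccc1 | intermediate
6 | 2,4‑bis(benzyloxy)‑6‑bromophenyl formate (not isolated) | O=COc1c(Br)cc(OCc2ccccc2)cc1OCc1ccccc1 | intermediate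
7 | 2,4‑bis(benzyloxy)‑6‑bromophenol | Oc1c(Br)cc(OCc2ccccc2)cc1OCc1ccccc1 | intermediate
8 | 1,5‑bis(benzyloxy)‑3‑bromo‑2‑methoxybenzene | COc1c(Br)cc(OCc2ccccc2)cc1OCc1ccccc1 | intermediate
9 | N‑[4,6‑bis(benzyloxy)‑2‑bromo‑3‑methoxybenzylidene]‑N‑methylmethanaminium chloride (not isolated) | C[N+](C)=Cc1c(Br)c(OC)c(OCc2ccccc2)cc1OCc1ccccc1.[Cl-] | intermediate
10 | 4,6‑bis(benzyloxy)‑2‑bromo‑3‑methoxybenzaldehyde | O=Cc1c(Br)c(OC)c(OCc2ccccc2)cc1OCc1ccccc1 | intermediate
11 | tributyl(methoxymethyl)stannane | CCCC[Sn](CCCC)(CCCC)COC | starting material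
12 | methoxymethyllithium (not isolated) | [Li]COC | intermediate
13 | rac‑1‑[4,6‑bis(benzyloxy)‑2‑bromo‑3‑methoxyphenyl]‑2‑methoxyethan‑1‑ol | COCC(O)c1c(Br)c(OC)c(OCc2ccccc2)cc1OCc1ccccc1 | intermediate
14 | 1‑[4,6‑bis(benzyloxy)‑2‑bromo‑3‑methoxyphenyl]‑2‑methoxyethan‑1‑one | COCC(=O)c1c(Br)c(OC)c(OCc2ccccc2)cc1OCc1ccccc1 | intermediate
15 | lithium (Z)‑1‑[4,6‑bis(benzyloxy)‑2‑bromo‑3‑methoxyphenyl]‑2‑methoxyethen‑1‑olate (not isolated) | CO/C=C(\[O-])c1c(Br)c(OC)c(OCc2ccccc2)cc1OCc1ccccc1.[Li+] | intermediate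
16 | 1,3‑bis[4,6‑bis(benzyloxy)‑2‑bromo‑3‑methoxyphenyl]‑3‑hydroxy‑2‑methoxypropan‑1‑one (racemic, syn and anti diastereomers) | COC(C(O)c1c(Br)c(OC)c(OCc2ccccc2)cc1OCc1ccccc1)C(=O)c1c(Br)c(OC)c(OCc2ccccc2)cc1OCc1ccccc1 | intermediate
17 | 1,3‑bis[4,6‑bis(benzyloxy)‑2‑bromo‑3‑methoxyphenyl]‑2‑methoxypropane‑1,3‑dione | COC(C(=O)c1c(Br)c(OC)c(OCc2ccccc2)cc1OCc1ccccc1)C(=O)c1c(Br)c(OC)c(OCc2ccccc2)cc1OCc1ccccc1 | intermediate
18 | caesium 1,3‑bis[4,6‑bis(benzyloxy)‑2‑bromo‑3‑methoxyphenyl]‑2‑methoxy‑3‑oxoprop‑1‑en‑1‑olate (delocalised, not isolated) | COC(C(=O)c1c(Br)c(OC)c(OCc2ccccc2)cc1OCc1ccccc1)=C([O-])c1c(Br)c(OC)c(OCc2ccccc2)cc1OCc1ccccc1.[Cs+] | intermediate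
19 | 5,7‑bis(benzyloxy)‑2‑[4,6‑bis(benzyloxy)‑2‑bromo‑3‑methoxyphenyl]‑3,8‑dimethoxychromen‑4‑one | COc1c(Br)c(-c2oc3c(OC)c(OCc4ccccc4)cc(OCc4ccccc4)c3c(=O)c2OC)c(OCc2ccccc2)cc1OCc1ccccc1 | intermediate
20 | 5,7,2',4'‑tetrahydroxy‑3,8,5'‑trimethoxyflavone | COc1cc(-c2oc3c(OC)c(O)cc(O)c3c(=O)c2OC)c(O)cc1O | target

Total step count: 11. Longest linear sequence: 11 steps (1 → 20; aldehyde 10 is used twice, in steps 6 and 8).

Steps most likely to fail

Step 10. Oxidative addition at the C–Br bond, which is flanked on both sides, may be slow, so base‑induced retro‑Claisen cleavage of the diketone or protodebromination could overtake ring closure. The fallback installs O1 as a phenol first and closes ring C through the O1–C2 bond. It sets out from ketone 14: hydroxylation of the bromide (Pd2(dba)3, t‑BuXPhos, KOH, dioxane–water, 90 °C) should give 1‑[4,6‑bis(benzyloxy)‑2‑hydroxy‑3‑methoxyphenyl]‑2‑methoxyethan‑1‑one F1. Claisen–Schmidt condensation of this with aldehyde 10 (KOH, EtOH, rt) should give (Z)‑1‑[4,6‑bis(benzyloxy)‑2‑hydroxy‑3‑methoxyphenyl]‑3‑[4,6‑bis(benzyloxy)‑2‑bromo‑3‑methoxyphenyl]‑2‑methoxyprop‑2‑en‑1‑one F2. Iodine‑catalysed oxidative cyclisation (I2 cat., DMSO, 120 °C) then returns to the route at 19.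

Step 8. Addition to the hindered, electron‑rich aldehyde may be incomplete and the aldol may revert on warming or work‑up. The fallback replaces the aldol and oxidation by a Claisen‑type C‑acylation. It sets out from aldehyde 10: Pinnick oxidation (NaClO2, NaH2PO4, 2‑methyl‑2‑butene, t‑BuOH–water) should give 4,6‑bis(benzyloxy)‑2‑bromo‑3‑methoxybenzoic acid F3. Oxalyl chloride with catalytic DMF in CH2Cl2 should give 4,6‑bis(benzyloxy)‑2‑bromo‑3‑methoxybenzoyl chloride F4. This acylates ketone 14 at carbon under soft enolisation (MgBr2·OEt2, i‑Pr2NEt, CH2Cl2) and comes back to the route at diketone 17, bypassing 16 and step 9.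

Step 5. Regiocontrol may erode toward attack between the two benzyloxy groups, or conversion may stall at the hindered position beside bromine. The fallback replaces electrophilic substitution by acidity‑driven deprotonation. It sets out from 8: LiN(i‑Pr)2 in THF at −78 °C should remove the ring hydrogen flanked by bromine and a benzyloxy group, expected to be the most acidic one, to give [4,6‑bis(benzyloxy)‑2‑bromo‑3‑methoxyphenyl]lithium F5. This is quenched cold with DMF, before benzyne formation can occur, and comes back to the route at aldehyde 10.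

Further compounds
F1 | step 10 | 1‑[4,6‑bis(benzyloxy)‑2‑hydroxy‑3‑methoxyphenyl]‑2‑methoxyethan‑1‑one | COCC(=O)c1c(O)c(OC)c(OCc2ccccc2)cc1OCc1ccccc1
F2 | step 10 | (Z)‑1‑[4,6‑bis(benzyloxy)‑2‑hydroxy‑3‑methoxyphenyl]‑3‑[4,6‑bis(benzyloxy)‑2‑bromo‑3‑methoxyphenyl]‑2‑methoxyprop‑2‑en‑1‑one | CO/C(=C\c1c(Br)c(OC)c(OCc2ccccc2)cc1OCc1ccccc1)C(=O)c1c(O)c(OC)c(OCc2ccccc2)cc1OCc1ccccc1
F3 | step 8 | 4,6‑bis(benzyloxy)‑2‑bromo‑3‑methoxybenzoic acid | O=C(O)c1c(Br)c(OC)c(OCc2ccccc2)cc1OCc1ccccc1
F4 | step 8 | 4,6‑bis(benzyloxy)‑2‑bromo‑3‑methoxybenzoyl chloride | O=C(Cl)c1c(Br)c(OC)c(OCc2ccccc2)cc1OCc1ccccc1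
F5 | step 5 | [4,6‑bis(benzyloxy)‑2‑bromo‑3‑methoxyphenyl]lithium | [Li]c1c(Br)c(OC)c(OCc2ccccc2)cc1OCc1ccccc1
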